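The route rests on treating C4 of the upper chroman (benzo ring A, pyran ring C) as a temporary ketone. C4 is bonded to C3 and to ring A at C4a, next to C8a, so one carbonyl both acidifies C3–H and activates a fluorine on C8a. In one operation the open 2-fluoroaryl benzyl ketone takes up formaldehyde at C3 (C2–C3) and the new alkoxide displaces fluoride (O1–C8a), closing ring C. The same carbonyl then sets C3 by transfer-hydrogenative dynamic kinetic resolution and becomes the cationic site where the linker arene enters trans to the C3 aryl. The lower chroman is made the same way.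

Key step: step 5

Assumption: no axial chirality is defined about the C4–aryl bond, so rotamers about this hindered bond are treated as one compound.

Notation: the upper chroman is benzo ring A and pyran ring C, its C3 aryl is ring B, the arene on C4 is ring D, and the lower chroman is pyran ring E and benzo ring F. Unprimed locants refer to the upper chroman. In names, U = (3R,4S)-7-(benzyloxy)-3-[3-(benzyloxy)-2,4-dimethoxyphenyl]chroman-4-yl.

Step 1
Reactants: 1 1-(2-fluoro-4-hydroxyphenyl)ethan-1-one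
Product: 2 1-[4-(benzyloxy)-2-fluorophenyl]ethan-1-one
Conditions: BnBr (1.1 equiv), K2CO3 (1.5 equiv), acetone, reflux
Reagents that add atoms: benzyl bromide, BrCc1ccccc1
Why: Williamson etherification of the phenol, needed because a free phenoxide para to the ketone would switch off the later fluoride displacement.

Step 2
Reactants: 3 2,6-dimethoxyphenol
Product: 4 2-(benzyloxy)-1,3-dimethoxybenzene
Conditions: BnBr (1.2 equiv), K2CO3 (2 equiv), DMF, 60 °C
Reagents that add atoms: benzyl bromide, BrCc1ccccc1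
Why: Williamson etherification of the flanked phenol, which protects the future ring-B hydroxyl as a hydrogenolyzable ether.

Step 3
Reactants: 4 2-(benzyloxy)-1,3-dimethoxybenzene
Product: 5 2-(benzyloxy)-4-bromo-1,3-dimethoxybenzene
Conditions: NBS (1.0 equiv), MeCN, 0 °C to rt
Reagents that add atoms: N-bromosuccinimide, O=C1CCC(=O)N1Br
Why: Electrophilic aromatic bromination should occur at C4, para to one methoxy and ortho to the other as in 1,2,3-trimethoxybenzene, because the twisted central benzyloxy group activates its own para position only weakly.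

Step 4
Reactants: 2 1-[4-(benzyloxy)-2-fluorophenyl]ethan-1-one, 5 2-(benzyloxy)-4-bromo-1,3-dimethoxybenzene
Product: 6 1-[4-(benzyloxy)-2-fluorophenyl]-2-[3-(benzyloxy)-2,4-dimethoxyphenyl]ethan-1-one
Conditions: Pd(OAc)2 (2 mol %), XPhos (4 mol %), K3PO4 (2.3 equiv), toluene, 90 °C
Reagents that add atoms: none
Why: Palladium-catalyzed ketone α-arylation (Buchwald–Hartwig type), in which the ortho-methoxy aryl bromide should stop at monoarylation and the mild phosphate base should leave the activated aryl fluoride untouched.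

Step 5
Reactants: 6 1-[4-(benzyloxy)-2-fluorophenyl]-2-[3-(benzyloxy)-2,4-dimethoxyphenyl]ethan-1-one
Product: 8 rac-7-(benzyloxy)-3-[3-(benzyloxy)-2,4-dimethoxyphenyl]chroman-4-one, via hydroxymethyl ketone 7 (not isolated)
Conditions: (CH2O)n (1.2 equiv), K2CO3 (2 equiv), DMF, 70 °C
Reagents that add atoms: formaldehyde (from paraformaldehyde), C=O
Why: Carbonate forms the enolate of 6, which adds to formaldehyde (aldol hydroxymethylation, C2–C3), and the alkoxide of 7 then attacks C8a in an addition–elimination (SNAr) that expels fluoride and forms O1–C8a. The closest known reaction types are the formaldehyde-based isoflavanone synthesis from deoxybenzoins and the heteroatom SNAr ring closures on ortho-fluoroaryl ketones that give chroman-4-ones and 4-quinolones. Ring C closes as a six-membered ring, formally 6-endo-trig with respect to the C8a=C4a bond that relays the negative charge to the C4 carbonyl (the fluoroaryl ketone acts as a vinylogous acyl fluoride). The new stereocenter C3 is formed without control and stays epimerizable beside the ketone, which is intended, because step 6 sets it by dynamic kinetic resolution. The step needs ring closure to outrun a second hydroxymethylation and loss of water to the 2-arylpropenone: aldol addition and dehydration are reversible whereas the intramolecular SNAr is not, formaldehyde is kept near one equivalent, and the 7-benzyloxy group is meta to C8a, so it does not deactivate that carbon as a free phenoxide would.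

Step 6
Reactants: 8 rac-7-(benzyloxy)-3-[3-(benzyloxy)-2,4-dimethoxyphenyl]chroman-4-one
Product: 9 (3R,4R)-7-(benzyloxy)-3-[3-(benzyloxy)-2,4-dimethoxyphenyl]chroman-4-ol (cis)
Conditions: RuCl(p-cymene)[(R,R)-TsDPEN] (2 mol %), HCO2H–Et3N (5:2), EtOAc, 40 °C
Reagents that add atoms: none
Why: Noyori asymmetric transfer hydrogenation with dynamic kinetic resolution: triethylamine epimerizes C3 through the enol, the (R,R) catalyst delivers hydride to the carbonyl face that makes C4 (R), and only the (3R) ketone accepts it anti to its C3 aryl, which should give the cis (3R,4R) alcohol.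

Step 7
Reactants: 10 3-bromo-5-methoxyphenol
Product: 11 (3-bromo-5-methoxyphenoxy)tri(propan-2-yl)silane
Conditions: iPr3SiCl (1.1 equiv), imidazole (2 equiv), DMF, rt
Reagents that add atoms: chlorotri(propan-2-yl)silane, CC(C)[Si](Cl)(C(C)C)C(C)C
Why: Imidazole-promoted silylation of the phenol; the bulky silyl ether protects the oxygen through step 8 and later shields its two ortho carbons in step 9.

Step 8
Reactants: 2 1-[4-(benzyloxy)-2-fluorophenyl]ethan-1-one, 11 (3-bromo-5-methoxyphenoxy)tri(propan-2-yl)silane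
Product: 12 1-[4-(benzyloxy)-2-fluorophenyl]-2-{3-methoxy-5-[tri(propan-2-yl)silyloxy]phenyl}ethan-1-one
Conditions: Pd(OAc)2 (2 mol %), XPhos (4 mol %), K3PO4 (2.3 equiv), toluene, 90 °C, 2 in 1.5-fold excess
Reagents that add atoms: none
Why: The same palladium-catalyzed ketone α-arylation as in step 4, with excess ketone to suppress diarylation by the unhindered bromide and phosphate base to keep the aryl silyl ether intact.

Step 9
Reactants: 9 (3R,4R)-7-(benzyloxy)-3-[3-(benzyloxy)-2,4-dimethoxyphenyl]chroman-4-ol, 12 1-[4-(benzyloxy)-2-fluorophenyl]-2-{3-methoxy-5-[tri(propan-2-yl)silyloxy]phenyl}ethan-1-one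
Product: 13 1-[4-(benzyloxy)-2-fluorophenyl]-2-{2-U-3-methoxy-5-[tri(propan-2-yl)silyloxy]phenyl}ethan-1-one
Conditions: Bi(OTf)3 (5 mol %), 4 Å MS, CH2Cl2, −30 to 0 °C, 9 added slowly to 12 (3 equiv)
Reagents that add atoms: none
Why: Friedel–Crafts benzylation (SN1) through the C4 cation stabilized by O1 and the 7-benzyloxy group: the arene should attack anti to the C3 aryl so that C4 becomes (S) and trans while C3 is untouched, the bulky silyl ether shields both of its ortho carbons and leaves the ring-D carbon between the methoxy group and the side chain as the reacting site, ring F of 12 is switched off by its ketone and fluorine, and excess 12 with slow addition of 9 limits self-alkylation by ring A.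

Step 10
Reactants: 13 1-[4-(benzyloxy)-2-fluorophenyl]-2-{2-U-3-methoxy-5-[tri(propan-2-yl)silyloxy]phenyl}ethan-1-one
Product: 15 1-[4-(benzyloxy)-2-fluorophenyl]-2-[5-(benzyloxy)-2-U-3-methoxyphenyl]ethan-1-one, via phenol 14 (not isolated)
Conditions: CsF (2 equiv), BnBr (1.2 equiv), DMF, rt
Reagents that add atoms: benzyl bromide, BrCc1ccccc1
Why: Fluoride cleaves the aryl silyl ether and the phenoxide is benzylated in the same flask (desilylative Williamson etherification), so that no free phenoxide is present when formaldehyde and fluoride appear in step 11.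

Step 11
Reactants: 15 1-[4-(benzyloxy)-2-fluorophenyl]-2-[5-(benzyloxy)-2-U-3-methoxyphenyl]ethan-1-one
Product: 17 7-(benzyloxy)-3-[5-(benzyloxy)-2-U-3-methoxyphenyl]chroman-4-one (both C3 epimers of the lower ring), via hydroxymethyl ketone 16 (not isolated)
Conditions: (CH2O)n (1.2 equiv), K2CO3 (2 equiv), DMF, 70 °C
Reagents that add atoms: formaldehyde (from paraformaldehyde), C=O
Why: The same aldol hydroxymethylation–SNAr domino as in step 5 closes ring E; the new lower C3 stereocenter forms as a labile epimer mixture beside the ketone and is corrected in step 12.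

Step 12
Reactants: 17 7-(benzyloxy)-3-[5-(benzyloxy)-2-U-3-methoxyphenyl]chroman-4-one
Product: 18 (3R,4R)-7-(benzyloxy)-3-[5-(benzyloxy)-2-U-3-methoxyphenyl]chroman-4-ol
Conditions: RuCl(p-cymene)[(R,R)-TsDPEN] (3 mol %), HCO2H–Et3N (5:2), EtOAc–DMF, 40 °C
Reagents that add atoms: none
Why: A second Noyori transfer hydrogenation with dynamic kinetic resolution, in which the catalyst rather than the remote upper stereocenters should select the (3R) epimer of the equilibrating ketone and give the cis (3R,4R) alcohol of the lower ring.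

Step 13
Reactants: 18 (3R,4R)-7-(benzyloxy)-3-[5-(benzyloxy)-2-U-3-methoxyphenyl]chroman-4-ol
Product: 19 (3R,4S)-3-(3-hydroxy-2,4-dimethoxyphenyl)-4-{4-hydroxy-2-[(3R)-7-hydroxychroman-3-yl]-6-methoxyphenyl}chroman-7-ol (CNP0305801.1)
Conditions: H2 (3 bar), Pd/C (10 wt % Pd), EtOAc–EtOH–AcOH, rt
Reagents that add atoms: none
Why: Palladium-catalyzed hydrogenolysis should remove the four benzyl ethers and the electron-rich benzylic C4 hydroxyl of the lower chroman in one operation, while lower C3 is not involved and keeps its (R) configuration.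

Compound list
1 | 1-(2-fluoro-4-hydroxyphenyl)ethan-1-one | CC(=O)c1ccc(O)cc1F | starting material
2 | 1-[4-(benzyloxy)-2-fluorophenyl]ethan-1-one | CC(=O)c1ccc(OCc2ccccc2)cc1F | intermediate
3 | 2,6-dimethoxyphenol | COc1cccc(OC)c1O | starting material
4 | 2-(benzyloxy)-1,3-dimethoxybenzene | COc1cccc(OC)c1OCc1ccccc1 | intermediate
5 | 2-(benzyloxy)-4-bromo-1,3-dimethoxybenzene | COc1ccc(Br)c(OC)c1OCc1ccccc1 | intermediate
6 | 1-[4-(benzyloxy)-2-fluorophenyl]-2-[3-(benzyloxy)-2,4-dimethoxyphenyl]ethan-1-one | COc1ccc(CC(=O)c2ccc(OCc3ccccc3)cc2F)c(OC)c1OCc1ccccc1 | intermediate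
7 | 1-[4-(benzyloxy)-2-fluorophenyl]-2-[3-(benzyloxy)-2,4-dimethoxyphenyl]-3-hydroxypropan-1-one (racemic, not isolated) | COc1ccc(C(CO)C(=O)c2ccc(OCc3ccccc3)cc2F)c(OC)c1OCc1ccccc1 | intermediate
8 | rac-7-(benzyloxy)-3-[3-(benzyloxy)-2,4-dimethoxyphenyl]chroman-4-one | COc1ccc(C2COc3cc(OCc4ccccc4)ccc3C2=O)c(OC)c1OCc1ccccc1 | intermediate
9 | (3R,4R)-7-(benzyloxy)-3-[3-(benzyloxy)-2,4-dimethoxyphenyl]chroman-4-ol | COc1ccc([C@@H]2COc3cc(OCc4ccccc4)ccc3[C@@H]2O)c(OC)c1OCc1ccccc1 | intermediate
10 | 3-bromo-5-methoxyphenol | COc1cc(O)cc(Br)c1 | starting material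
11 | (3-bromo-5-methoxyphenoxy)tri(propan-2-yl)silane | COc1cc(Br)cc(O[Si](C(C)C)(C(C)C)C(C)C)c1 | intermediate
12 | 1-[4-(benzyloxy)-2-fluorophenyl]-2-{3-methoxy-5-[tri(propan-2-yl)silyloxy]phenyl}ethan-1-one | COc1cc(CC(=O)c2ccc(OCc3ccccc3)cc2F)cc(O[Si](C(C)C)(C(C)C)C(C)C)c1 | intermediate
13 | 1-[4-(benzyloxy)-2-fluorophenyl]-2-{2-[(3R,4S)-7-(benzyloxy)-3-[3-(benzyloxy)-2,4-dimethoxyphenyl]chroman-4-yl]-3-methoxy-5-[tri(propan-2-yl)silyloxy]phenyl}ethan-1-one | COc1ccc([C@@H]2COc3cc(OCc4ccccc4)ccc3[C@H]2c2c(OC)cc(O[Si](C(C)C)(C(C)C)C(C)C)cc2CC(=O)c2ccc(OCc3ccccc3)cc2F)c(OC)c1OCc1ccccc1 | intermediate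
14 | 1-[4-(benzyloxy)-2-fluorophenyl]-2-{2-[(3R,4S)-7-(benzyloxy)-3-[3-(benzyloxy)-2,4-dimethoxyphenyl]chroman-4-yl]-5-hydroxy-3-methoxyphenyl}ethan-1-one (not isolated) | COc1ccc([C@@H]2COc3cc(OCc4ccccc4)ccc3[C@H]2c2c(OC)cc(O)cc2CC(=O)c2ccc(OCc3ccccc3)cc2F)c(OC)c1OCc1ccccc1 | intermediate
15 | 1-[4-(benzyloxy)-2-fluorophenyl]-2-{5-(benzyloxy)-2-[(3R,4S)-7-(benzyloxy)-3-[3-(benzyloxy)-2,4-dimethoxyphenyl]chroman-4-yl]-3-methoxyphenyl}ethan-1-one | COc1ccc([C@@H]2COc3cc(OCc4ccccc4)ccc3[C@H]2c2c(OC)cc(OCc3ccccc3)cc2CC(=O)c2ccc(OCc3ccccc3)cc2F)c(OC)c1OCc1ccccc1 | intermediate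
16 | 1-[4-(benzyloxy)-2-fluorophenyl]-2-{5-(benzyloxy)-2-[(3R,4S)-7-(benzyloxy)-3-[3-(benzyloxy)-2,4-dimethoxyphenyl]chroman-4-yl]-3-methoxyphenyl}-3-hydroxypropan-1-one (both C2 epimers, not isolated) | COc1ccc([C@@H]2COc3cc(OCc4ccccc4)ccc3[C@H]2c2c(OC)cc(OCc3ccccc3)cc2C(CO)C(=O)c2ccc(OCc3ccccc3)cc2F)c(OC)c1OCc1ccccc1 | intermediate
17 | 7-(benzyloxy)-3-{5-(benzyloxy)-2-[(3R,4S)-7-(benzyloxy)-3-[3-(benzyloxy)-2,4-dimethoxyphenyl]chroman-4-yl]-3-methoxyphenyl}chroman-4-one (both C3 epimers of the lower ring) | COc1ccc([C@@H]2COc3cc(OCc4ccccc4)ccc3[C@H]2c2c(OC)cc(OCc3ccccc3)cc2C2COc3cc(OCc4ccccc4)ccc3C2=O)c(OC)c1OCc1ccccc1 | intermediate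
18 | (3R,4R)-7-(benzyloxy)-3-{5-(benzyloxy)-2-[(3R,4S)-7-(benzyloxy)-3-[3-(benzyloxy)-2,4-dimethoxyphenyl]chroman-4-yl]-3-methoxyphenyl}chroman-4-ol | COc1ccc([C@@H]2COc3cc(OCc4ccccc4)ccc3[C@H]2c2c(OC)cc(OCc3ccccc3)cc2[C@@H]2COc3cc(OCc4ccccc4)ccc3[C@@H]2O)c(OC)c1OCc1ccccc1 | intermediate
19 | (3R,4S)-3-(3-hydroxy-2,4-dimethoxyphenyl)-4-{4-hydroxy-2-[(3R)-7-hydroxychroman-3-yl]-6-methoxyphenyl}chroman-7-ol | COc1ccc([C@@H]2COc3cc(O)ccc3[C@H]2c2c(OC)cc(O)cc2[C@@H]2COc3cc(O)ccc3C2)c(OC)c1O | target

Total step count: 13.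
Longest linear sequence: 10 steps (steps 2, 3, 4, 5, 6, 9, 10, 11, 12, 13); steps 1 and 7–8 are side branches.

Steps most likely to fail

Step 9. The hindered ring-D carbon may be outrun by three processes: capture of the C4 cation by ring A of a second molecule, loss of the C3 proton (which would also erase C3), or attack at the ring-D carbon para to the methoxy group. The fallback sets out from 12 (with 9) and changes the control element from steric shielding to a free, more nucleophilic phenol. 12 is desilylated with Bu4NF in THF to 1-[4-(benzyloxy)-2-fluorophenyl]-2-(3-hydroxy-5-methoxyphenyl)ethan-1-one F1. 9 is then condensed with F1 (3 equiv) in hexafluoroisopropanol at 0 °C without a metal catalyst, a hydrogen-bond-promoted dehydrative Friedel–Crafts alkylation para to the free hydroxyl. This should give phenol 14, which is isolated and benzylated (BnBr, K2CO3, DMF) to 15, where the route continues.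

Step 12. Hydride transfer to the ketone beside the heavily ortho-substituted ring D may be slow, or facial selection may be poor, so that the dynamic resolution gives mixed epimers. The fallback sets out from 17 and sets lower C3 on an alkene instead of a ketone. NaBH4 in THF–MeOH should give the epimeric alcohols 7-(benzyloxy)-3-[5-(benzyloxy)-2-U-3-methoxyphenyl]chroman-4-ol F2. Dehydration with catalytic pTsOH in toluene at 60 °C should give 7-(benzyloxy)-3-[5-(benzyloxy)-2-U-3-methoxyphenyl]-2H-chromene F3. Asymmetric hydrogenation with [Ir(cod)((S)-tBu-PHOX)]BArF (or its enantiomer, whichever delivers the (3R) chroman) under H2 in CH2Cl2 should give (3R)-7-(benzyloxy)-3-[5-(benzyloxy)-2-U-3-methoxyphenyl]chroman F4. Hydrogenolysis (H2, Pd/C, EtOAc–EtOH) then cleaves the four benzyl ethers and comes back to the route at 19.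

Step 13. Acid-promoted dehydration of the benzylic alcohol before C–O cleavage, followed by unselective alkene hydrogenation, would scramble lower C3; incomplete C–O hydrogenolysis is the other failure. The fallback sets out from 18 and removes the oxygen by a radical path that cannot touch C3 (Barton–McCombie deoxygenation). NaH, CS2 and MeI in THF should give O-{(3R,4R)-7-(benzyloxy)-3-[5-(benzyloxy)-2-U-3-methoxyphenyl]chroman-4-yl} S-methyl carbonodithioate F5. Bu3SnH with AIBN in toluene at 80 °C should then give (3R)-7-(benzyloxy)-3-[5-(benzyloxy)-2-U-3-methoxyphenyl]chroman F6 (the same compound as F4). Neutral hydrogenolysis (H2, Pd/C, EtOAc–EtOH) cleaves only the benzyl ethers and comes back to the route at 19.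

Further compounds
F1 | step 9 | 1-[4-(benzyloxy)-2-fluorophenyl]-2-(3-hydroxy-5-methoxyphenyl)ethan-1-one | COc1cc(O)cc(CC(=O)c2ccc(OCc3ccccc3)cc2F)c1
F2 | step 12 | 7-(benzyloxy)-3-{5-(benzyloxy)-2-[(3R,4S)-7-(benzyloxy)-3-[3-(benzyloxy)-2,4-dimethoxyphenyl]chroman-4-yl]-3-methoxyphenyl}chroman-4-ol (epimers at lower C3 and C4) | COc1ccc([C@@H]2COc3cc(OCc4ccccc4)ccc3[C@H]2c2c(OC)cc(OCc3ccccc3)cc2C2COc3cc(OCc4ccccc4)ccc3C2O)c(OC)c1OCc1ccccc1
F3 | step 12 | 7-(benzyloxy)-3-{5-(benzyloxy)-2-[(3R,4S)-7-(benzyloxy)-3-[3-(benzyloxy)-2,4-dimethoxyphenyl]chroman-4-yl]-3-methoxyphenyl}-2H-chromene | COc1ccc([C@@H]2COc3cc(OCc4ccccc4)ccc3[C@H]2c2c(OC)cc(OCc3ccccc3)cc2C2=Cc3ccc(OCc4ccccc4)cc3OC2)c(OC)c1OCc1ccccc1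
F4 | step 12 | (3R)-7-(benzyloxy)-3-{5-(benzyloxy)-2-[(3R,4S)-7-(benzyloxy)-3-[3-(benzyloxy)-2,4-dimethoxyphenyl]chroman-4-yl]-3-methoxyphenyl}chroman | COc1ccc([C@@H]2COc3cc(OCc4ccccc4)ccc3[C@H]2c2c(OC)cc(OCc3ccccc3)cc2[C@@H]2COc3cc(OCc4ccccc4)ccc3C2)c(OC)c1OCc1ccccc1
F5 | step 13 | O-{(3R,4R)-7-(benzyloxy)-3-{5-(benzyloxy)-2-[(3R,4S)-7-(benzyloxy)-3-[3-(benzyloxy)-2,4-dimethoxyphenyl]chroman-4-yl]-3-methoxyphenyl}chroman-4-yl} S-methyl carbonodithioate | COc1ccc([C@@H]2COc3cc(OCc4ccccc4)ccc3[C@H]2c2c(OC)cc(OCc3ccccc3)cc2[C@@H]2COc3cc(OCc4ccccc4)ccc3[C@@H]2OC(=S)SC)c(OC)c1OCc1ccccc1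
F6 | step 13 | (3R)-7-(benzyloxy)-3-{5-(benzyloxy)-2-[(3R,4S)-7-(benzyloxy)-3-[3-(benzyloxy)-2,4-dimethoxyphenyl]chroman-4-yl]-3-methoxyphenyl}chroman | COc1ccc([C@@H]2COc3cc(OCc4ccccc4)ccc3[C@H]2c2c(OC)cc(OCc3ccccc3)cc2[C@@H]2COc3cc(OCc4ccccc4)ccc3C2)c(OC)c1OCc1ccccc1
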